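3.12 h is the number to carry: τ, the time constant of the slow fall of substrate, a reading taken from the red run between 5.00 min and 40.0 min, after its quick early drop.

- red: substrate 0.20 M; reagent in the second phase 0.12 M; run made earlier
- flask: substrate 0.10 M; reagent in the second phase 0.120 M; time 2.0 h; volume of the second phase over the first 1.0

red run (percent of the substrate charged)

| time / min | target / % | substrate / % |
|---|---|---|
| 5.00 | 3 | 82 |
| 12.0 | 4 | 77 |
| 25.0 | 15 | 70 |
| 40.0 | 15 | 68 |

(readings scatter by 1.5 percentage points)

- in the second phase: reagent in the second phase; everything else is in the first
- charges count per volume of the first phase; a concentration in a rate is the amount of a species over the volume of its own phase; every rate counts per litre of the first phase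
- the numbers in the tables scatter with a standard deviation of 1.5 percentage points
- the earlier runs hold the two phases in the same ratio of volumes as the flask asked about

- amount of target at 2.0 h, in percent of the substrate charged
- the change that raises the amount of target at 2.0 h, in percent of the substrate charged most ("none" if none brings more than 2 percentage points) (west / north-west / none)
- amount of target at 2.0 h, in percent of the substrate charged, after north-west

- west: doubling the transfer coefficient of the reagent in the second phase, all else as stated
- north-west: doubling the amount of reagent in the second phase, all else as stated

My own reckoning freezes the reagent, which makes the conversion pseudo-first-order at fixed τ. You then take target as one minus exp(−t/τ), which gives 47.4% for the flask at 2.0 h. Taking τ as inversely proportional to the reagent charge, doubling that charge gives 72.3%.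

The forecast, reading the runs as “fast reversible uptake”, gives 43%, names north-west as the best change and gives 62% after it. Both figures are lower than mine.

The simulation gives 42.4%. North-west gains 26 percentage points and reaches 68.2%, while west gains 1.5 points, so the best change is north-west.

    reagent in the reaction phase ⇌ reagent in the second phase, rate k1*([reagent in the reaction phase] - [reagent in the second phase]/K1) per volume of the first phase (partition coefficient = 41.0, kL = 0.0230 /s)
    substrate + reagent in the reaction phase → target (k = 0.0490 /M/s)
    substrate ⇌ dormant form (K = 0.210, k = 0.00140 /s)
    target → over-reaction product (k = 8.50 × 10⁻⁶ /s)

The 47.4% from the frozen τ is higher than the 42.4% of the flask, whose reagent in the second phase is down to 62.0% of its charge at 2.00 h. A neighbour flask charged with 0.060 M of substrate keeps 74.0% of its reagent charge in the second phase at 2.00 h and gives 46.9%, against 47.4% from τ. The asked time is 0.641 of τ, and the flask is not at rest, with 46.2% of its substrate left. At ten times the time, substrate stands at 4.64%, target has gained 16 points to reach 58.1%, and over-reaction product has gained 35 points to reach 36.3%.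

The data are calculated from invented constants, noise included.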